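I decided to count partner from the charges before reading the curve.

- maple: substrate 0.065 M; partner 0.60 equiv; protic impurity 0.0195 M; free catalyst 1 mol%; stray impurity 0.20 mM; the very flask that is asked about, followed so far
- flask: substrate 0.065 M; partner 0.600 equiv; protic impurity 0.0195 M; free catalyst 1 mol%; stray impurity 0.20 mM; time 12 h

1. target, in percent of the substrate first charged, at 12 h
2. the option that brings most further target ("none" if no option brings more than 2 percentage points) (zeta / epsilon / delta / eta / none)
3. target present, with what was taken out counted in, in percent of the substrate first charged, after zeta
4. target present, with what was taken out counted in, in percent of the substrate first charged, after delta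

- zeta: at 12 h add free catalyst, 100 % of the amount charged, then wait 6.0 h
- epsilon: at 12 h take out 90 % of the target then present, then wait 6.0 h
- delta: change nothing and wait 6.0 h more
- eta: at 12 h add partner, 50.0 % of the amount charged, then wait 6.0 h

- what is taken out of target is counted as made
- the numbers in the tables scatter with a standard deviation of 0.5 percentage points
- additions bring no volume worth counting

The flask holds 0.065 M of substrate and 0.0390 M of partner, so partner is the limiting reagent. But protic impurity also takes partner, and 0.0195 M of it was charged. So I reckoned the partner budget, meaning partner charged less protic impurity charged, one for one, in percent of the substrate charged: 30.0 %.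

- maple (time / h: target / %): 2.00: 25.9; 4.00: 27.3; 5.00: 24.6; 8.00: 18.1

(each reading ± 0.5 percentage points)

The highest maple reading, 27.3 % at 4.00 h, stood below that budget, but later readings fell to 18.1 % at 8.00 h, so target was being lost in the flask. Of the options, eta adds partner, worth 30.0 % of the substrate, so I looked there for new target.

The forecast gave 12 % for now (10.8 % to 13.2 %), eta as best, 5 % after zeta and 6.5 % after delta, on the grounds that “partner has run out, not catalyst”.

The flask gives 13.3 % at 12 h, eta as best with 10 percentage points, 9.85 % after zeta and 10.7 % after delta, so the forecast is right within its tolerance on each.

    substrate + free catalyst ⇌ catalyst intermediate A (K = 18.0 L mol⁻¹, k = 6.20 L mol⁻¹ s⁻¹)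
    catalyst intermediate A ⇌ catalyst intermediate B (K = 0.230, k = 4.30 s⁻¹)
    partner + catalyst intermediate B → catalyst intermediate C (k = 4.80 L mol⁻¹ s⁻¹)
    catalyst intermediate C → by-product + catalyst intermediate D (k = 0.0680 s⁻¹)
    catalyst intermediate D → free catalyst + target (k = 0.0310 s⁻¹)
    partner + protic impurity → quenched reagent (k = 0.00750 L mol⁻¹ s⁻¹)
    free catalyst + stray impurity → spent catalyst (k = 59.0 L mol⁻¹ s⁻¹)
    target + free catalyst ⇌ isomer of the product + free catalyst, rate k8*[free catalyst]*[target] forward; the back reaction follows from the equilibrium constant (K = 3.00, k = 0.180 L mol⁻¹ s⁻¹)

At 12.0 h this flask held 0.0252 M of by-product and 0.0138 M of quenched reagent, together 0.0390 M against 0.0390 M of partner charged, with 0 % of partner left. The by-product equals 38.8 % of the substrate, above the budget, while 29 % of the protic impurity, worth 8.70 % of the substrate, remained.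

In a neighbour flask, charged like this one but with 2.40 equiv of partner, the budget comes to 210 % of the substrate, so substrate becomes limiting and 45.8 % of the partner charge should remain. That computed flask holds 45.8 % of partner and 0 % of substrate at 12.0 h.

The earlier runs and the new flask are simulated for an exercise; the scatter is artificial.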